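**Strategy.** Ring B of the target is the cyclopentane C1–C5–C6–C7–C11 (C1 quaternary ring-fusion carbon, C5 ring-fusion CH, C6 the C(Me)(CO2Me) carbon, C7 allylic bridgehead CH, C11 bridging CH2). It is opened at C1–C5 and C7–C11, leaving a 1,1-disubstituted alkene (C1=C11) tethered to the C5–C6–C7 unit of a trans-vinylcyclopropane; the step exploits that C5 and C7 both sit on the saturated quaternary C6. One rhodium-catalysed intramolecular [3+2] cycloaddition closes rings A and B. The cyclopropane, from an enantioselective intramolecular cyclopropanation, hands on the C5/C6 configuration. Ring C follows by aldol condensation, the acyloxy-dihydropyran by enol lactone reduction and acylation.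

Key step: step 9

Atom labels used below: ring A = C1–C2–C3–C4–C5 (C2 bears the acetal carbon C13); ring B = C1, C5, C6, C7, C11; ring C = C1, C11, C7, C8, C9, C10 (C10 bears the enol-ether CH, C12).

Remark: C2 is formed racemic in step 2 and is carried as a mixture of both epimers (left undefined in the SMILES of 5 to 23); it stays next to the C13 carbonyl and should be brought to the cis-fused configuration in steps 15 to 17.

Step 1
Reactants: 1 3,3-dimethoxybutan-2-one; 2 tert-butyl 2-(diethoxyphosphoryl)acetate
Product: 3 tert-butyl (2E)-4,4-dimethoxy-3-methylpent-2-enoate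
Conditions: NaH, THF, 0 °C to 60 °C
Reagents that add atoms: none
Why: Horner–Wadsworth–Emmons olefination of the α,α-dialkoxy ketone should give the β-methyl enoate (E major, both isomers serve) that holds the masked acetyl group (C10, C9), the future C11 and the C13 carboxyl.

Step 2
Reactants: 3 tert-butyl (2E)-4,4-dimethoxy-3-methylpent-2-enoate; 4 5-bromo-2-methylpent-2-ene
Product: 5 tert-butyl 4,4-dimethoxy-3-methylidene-2-(4-methylpent-3-en-1-yl)pentanoate
Conditions: LiN(i-Pr)2, THF/DMPU, −78 °C; then 4, NaI (cat.), −78 °C to 0 °C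
Reagents that add atoms: none
Why: γ-Deprotonation gives the lithium dienolate, which is alkylated at the α-carbon (deconjugative alkylation), so the C2–C3 bond and the C1=C11 methylidene should form together, with C2 racemic.

Step 3
Reactants: 5 tert-butyl 4,4-dimethoxy-3-methylidene-2-(4-methylpent-3-en-1-yl)pentanoate
Product: 6 tert-butyl 2-[(3E)-5-hydroxy-4-methylpent-3-en-1-yl]-4,4-dimethoxy-3-methylidenepentanoate
Conditions: SeO2 (0.5 equiv), t-BuOOH, CH2Cl2, rt
Reagents that add atoms: selenium dioxide, O=[Se]=O; tert-butyl hydroperoxide, CC(C)(C)OO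
Why: Selenium dioxide allylic oxidation (ene reaction, then [2,3]-shift) should attack the electron-rich trisubstituted alkene at its (E)-methyl group, giving the (E)-allylic alcohol whose geometry later places CH3 on C6 cis to C4.

Step 4
Reactants: 6 tert-butyl 2-[(3E)-5-hydroxy-4-methylpent-3-en-1-yl]-4,4-dimethoxy-3-methylidenepentanoate
Product: 8 allylic diazoacetate of alcohol 6, via bromoacetate 7 (not isolated)
Conditions: BrCH2COBr, NaHCO3, MeCN, 0 °C; then TsNHNHTs, DBU, THF, 0 °C
Reagents that add atoms: bromoacetyl bromide, BrCC(Br)=O; N,N'-bis(4-methylbenzenesulfonyl)hydrazine, Cc1ccc(cc1)S(=O)(=O)NNS(=O)(=O)c1ccc(C)cc1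
Why: O-Acylation, then N-alkylation of the bis-sulfonylhydrazine and double sulfinate elimination, is a standard diazoacetate synthesis and should tolerate the ketal and both alkenes.

Step 5
Reactants: 8 allylic diazoacetate of alcohol 6
Product: 9 cyclopropane-fused γ-lactone (1R,5S,6R)-5-methyl-6-alkyl-3-oxabicyclo[3.1.0]hexan-2-one
Conditions: Rh2(MPPIM)4 (1 mol%; dirhodium tetrakis[methyl 2-oxo-1-(3-phenylpropanoyl)imidazolidine-4-carboxylate], divalent rhodium; ligand enantiomer chosen for the drawn configuration of 9), CH2Cl2, 40 °C, slow addition of 8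
Reagents that add atoms: none
Why: Dirhodium carboxamidate-catalysed enantioselective intramolecular cyclopropanation of an allylic diazoacetate should keep the alkene geometry (CH3 cis to the side chain, lactone cis-fused), and the MPPIM ligand sphere, which is the one suited to 2-methylallyl substrates, should set C5, C6 and C7 absolutely.

Step 6
Reactants: 9 cyclopropane-fused γ-lactone
Product: 10 cyclopropane-fused lactol (anomers)
Conditions: i-Bu2AlH (1.1 equiv), CH2Cl2, −78 °C
Reagents that add atoms: none
Why: Partial hydride reduction of the strained γ-lactone to the lactol should outrun attack on the hindered tert-butyl ester at −78 °C.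

Step 7
Reactants: 10 cyclopropane-fused lactol
Product: 11 vinylcyclopropane alcohol
Conditions: Ph3PCH3Br, KOt-Bu, THF, 0 °C to rt
Reagents that add atoms: methyltriphenylphosphonium bromide, C[P+](c1ccccc1)(c1ccccc1)c1ccccc1.[Br-]
Why: Wittig methylenation of the open cis-aldehyde form of the lactol should give the vinylcyclopropane with the vinyl group cis to CH2OH and trans to the ene tether, as fixed in step 5.

Step 8
Reactants: 11 vinylcyclopropane alcohol
Product: 12 vinylcyclopropane silyl ether
Conditions: t-BuMe2SiCl, imidazole, DMF, rt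
Reagents that add atoms: tert-butyldimethylsilyl chloride, CC(C)(C)[Si](C)(C)Cl
Why: Silylation of the primary alcohol removes a metal-binding hydroxyl next to the cyclopropane before the key step.

Step 9
Reactants: 12 vinylcyclopropane silyl ether
Product: 13 cis-bicyclo[3.3.0]octane cycloadduct (rings A and B)
Conditions: [Rh(CO)2Cl]2 (5 mol%), toluene, 110 °C
Reagents that add atoms: none
Why: Monovalent rhodium should add oxidatively to the allylic C5–C7 cyclopropane bond to give a π-allyl (C7–C8–CH2)/σ-alkyl (C5) rhodacycle, the tethered C1=C11 alkene then inserts into the Rh–C5 bond, and C–C reductive elimination joins C11 to the allyl terminus C7 and restores the vinyl group. The closest known reaction type is the rhodium-catalysed intramolecular [3+2] cycloaddition of trans-2-ene-vinylcyclopropanes, applied here to a cyclopropane with a fully substituted third carbon and a 1,1-disubstituted alkene. Ring A closes by 5-exo migratory insertion (C5 onto the internal alkene carbon C1 across a three-atom tether) and ring B by reductive elimination from the resulting six-membered rhodacycle, a net [σ2+π2] union of the C5–C7 bond with the alkene. C5 keeps its cyclopropane configuration (retention in oxidative addition and insertion), so CH3 on C6 stays cis to C4; C1 is fixed by the obligatory cis fusion of the bicyclo[3.3.0]octane; C7 should be delivered with the vinyl group cis to CH2OSi (retention), and an error there is corrected in step 13 because the derived aldehyde is epimerisable. The step needs cleavage of C5–C7 rather than C6–C7 and [3+2] rather than [5+2]: the first is secured by the quaternary, acceptor-free C6 (carboxyl held at the alcohol level as a silyl ether) and by the tether on C5, the second by the trans relation of vinyl group and tether.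

Step 10
Reactants: 13 cis-bicyclo[3.3.0]octane cycloadduct
Product: 16 keto acid (C6 carboxylic acid with C1 acetyl group), via keto alcohol 14 (not isolated), via keto aldehyde 15 (not isolated)
Conditions: CrO3, H2SO4, H2O, acetone, 0 °C
Reagents that add atoms: chromium trioxide, O=[Cr](=O)=O; water, O
Why: Jones oxidation: the acidic medium should cleave the primary silyl ether and the dimethyl ketal, and hexavalent chromium takes the neopentyl alcohol through the non-enolisable aldehyde to the acid, giving C6 its carboxyl with the configuration from step 5.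

Step 11
Reactants: 16 keto acid
Product: 17 keto methyl ester
Conditions: Me3SiCHN2, toluene/MeOH, rt
Reagents that add atoms: (trimethylsilyl)diazomethane, C[Si](C)(C)C=[N+]=[N-]
Why: Diazoalkane esterification should methylate the hindered acid without touching the ketone or the tert-butyl ester.

Step 12
Reactants: 17 keto methyl ester
Product: 19 keto aldehyde (C7–CHO), via ozonide 18 (not isolated)
Conditions: O3, CH2Cl2, −78 °C; then PPh3, −78 °C to rt
Reagents that add atoms: ozone, [O-][O+]=O
Why: Ozonolysis with reductive work-up should cut the only alkene, the vinyl group, to the C8 aldehyde.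

Step 13
Reactants: 19 keto aldehyde
Product: 21 tricyclic enone (ring C closed), via aldol adduct 20 (not isolated)
Conditions: pyrrolidine (0.5 equiv), AcOH (0.5 equiv), toluene, 60 °C
Reagents that add atoms: none
Why: Amine-catalysed intramolecular aldol condensation (C9 of the methyl ketone onto the C8 aldehyde, then elimination) should close ring C as a bicyclo[3.2.1]octenone, and since only the C7 epimer with CHO cis to the acetyl group can cyclise while C7 equilibrates through its enamine, C7 is secured here.

Step 14
Reactants: 21 tricyclic enone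
Product: 22 methyl dienol ether (E/Z at C10=C12)
Conditions: MeOCH2PPh3Cl, KN(SiMe3)2, THF, 0 °C to rt
Reagents that add atoms: (methoxymethyl)triphenylphosphonium chloride, COC[P+](c1ccccc1)(c1ccccc1)c1ccccc1.[Cl-]
Why: Wittig olefination with the methoxymethylidene ylide adds C12, and because the ketone cannot enolise (C1 quaternary, C9 vinylic, C7 bridgehead) 1,2-addition should prevail despite hindrance.

Step 15
Reactants: 22 methyl dienol ether
Product: 24 dienol lactone (cis-fused), via aldehyde acid 23 (not isolated)
Conditions: CF3CO2H/CH2Cl2 (1:4), H2O (3 equiv), 0 °C to rt; evaporate; then Ac2O, NaOAc, 100 °C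
Reagents that add atoms: water, O
Why: Acidolysis should remove the tert-butyl ester and hydrolyse the dienol ether, and enol lactonisation of the resulting 5-oxo acid with acetic anhydride and sodium acetate gives the conjugated dienol lactone, C2 epimerising through the mixed anhydride and the lactone enolate towards the cis ring fusion (as in nepetalactone).

Step 16
Reactants: 24 dienol lactone
Product: 25 lactol (anomers)
Conditions: i-Bu2AlH (1.05 equiv), CH2Cl2, −78 °C
Reagents that add atoms: none
Why: Low-temperature hydride reduction of the enol lactone should stop at the lactol (as nepetalactone gives nepetalactol), the neopentyl methyl ester on C6 being far less reactive.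

Step 17
Reactants: 25 lactol
Product: 26 target (CNP0315847.1)
Conditions: 3-methylbutanoyl chloride, pyridine, DMAP (cat.), CH2Cl2, 0 °C
Reagents that add atoms: 3-methylbutanoyl chloride, CC(C)CC(Cl)=O
Why: O-Acylation of the lactol, which equilibrates by ring–chain tautomerism (this also lets C2 epimerise), should trap the anomer with the acyloxy group on the convex face, trans to the C2–C3 bond and pseudoaxial (anomeric effect), as in the target.

**Compound list**

1 | 3,3-dimethoxybutan-2-one | CC(=O)C(C)(OC)OC | starting material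
2 | tert-butyl 2-(diethoxyphosphoryl)acetate | CCOP(=O)(OCC)CC(=O)OC(C)(C)C | starting material
3 | tert-butyl (2E)-4,4-dimethoxy-3-methylpent-2-enoate | CC(OC)(OC)/C(C)=C/C(=O)OC(C)(C)C | intermediate
4 | 5-bromo-2-methylpent-2-ene | CC(C)=CCCBr | starting material
5 | tert-butyl 4,4-dimethoxy-3-methylidene-2-(4-methylpent-3-en-1-yl)pentanoate (racemic) | CC(C)=CCCC(C(=O)OC(C)(C)C)C(=C)C(C)(OC)OC | intermediate
6 | tert-butyl 2-[(3E)-5-hydroxy-4-methylpent-3-en-1-yl]-4,4-dimethoxy-3-methylidenepentanoate (racemic) | C/C(CO)=C\CCC(C(=O)OC(C)(C)C)C(=C)C(C)(OC)OC | intermediate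
7 | tert-butyl 2-[(3E)-5-(2-bromoacetoxy)-4-methylpent-3-en-1-yl]-4,4-dimethoxy-3-methylidenepentanoate | BrCC(=O)OC/C(C)=C/CCC(C(=O)OC(C)(C)C)C(=C)C(C)(OC)OC | intermediate (not isolated)
8 | tert-butyl 2-[(3E)-5-(2-diazoacetoxy)-4-methylpent-3-en-1-yl]-4,4-dimethoxy-3-methylidenepentanoate | [N-]=[N+]=CC(=O)OC/C(C)=C/CCC(C(=O)OC(C)(C)C)C(=C)C(C)(OC)OC | intermediate
9 | tert-butyl 4,4-dimethoxy-3-methylidene-2-{2-[(1R,5S,6R)-5-methyl-2-oxo-3-oxabicyclo[3.1.0]hexan-6-yl]ethyl}pentanoate (side chain exo, cis to the 5-methyl group; both epimers at the ester-bearing carbon) | O=C1OC[C@@]2(C)[C@H](CCC(C(=O)OC(C)(C)C)C(=C)C(C)(OC)OC)[C@@H]12 | intermediate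
10 | corresponding lactol, 2-hydroxy-3-oxabicyclo[3.1.0]hexane (anomers) | OC1OC[C@@]2(C)[C@H](CCC(C(=O)OC(C)(C)C)C(=C)C(C)(OC)OC)[C@@H]12 | intermediate
11 | tert-butyl 2-{2-[(1R,2S,3R)-3-ethenyl-2-(hydroxymethyl)-2-methylcyclopropyl]ethyl}-4,4-dimethoxy-3-methylidenepentanoate (vinyl cis to CH2OH, trans to the chain) | OC[C@@]1(C)[C@H](CCC(C(=O)OC(C)(C)C)C(=C)C(C)(OC)OC)[C@H]1C=C | intermediate
12 | tert-butyldimethylsilyl ether of 11 | CC(C)(C)[Si](C)(C)OC[C@@]1(C)[C@H](CCC(C(=O)OC(C)(C)C)C(=C)C(C)(OC)OC)[C@H]1C=C | intermediate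
13 | tert-butyl 4-{[(tert-butyldimethylsilyl)oxy]methyl}-6a-(1,1-dimethoxyethyl)-5-ethenyl-4-methyloctahydropentalene-1-carboxylate (cis-fused; 4-CH3 cis to the ring A carbon C4 of the text; 5-vinyl cis to CH2OSi and to the 6a substituent) | CC(C)(C)[Si](C)(C)OC[C@]1(C)[C@H](C=C)C[C@]2(C(C)(OC)OC)[C@H]1CCC2C(=O)OC(C)(C)C | intermediate
14 | 6a-acetyl-4-(hydroxymethyl) analogue of 13 (ketal and silyl ether removed) | OC[C@]1(C)[C@H](C=C)C[C@]2(C(C)=O)[C@H]1CCC2C(=O)OC(C)(C)C | intermediate (not isolated)
15 | 6a-acetyl-4-formyl analogue | O=C[C@]1(C)[C@H](C=C)C[C@]2(C(C)=O)[C@H]1CCC2C(=O)OC(C)(C)C | intermediate (not isolated)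
16 | 6a-acetyl-1-(tert-butoxycarbonyl)-5-ethenyl-4-methyloctahydropentalene-4-carboxylic acid | OC(=O)[C@]1(C)[C@H](C=C)C[C@]2(C(C)=O)[C@H]1CCC2C(=O)OC(C)(C)C | intermediate
17 | methyl ester of 16 | COC(=O)[C@]1(C)[C@H](C=C)C[C@]2(C(C)=O)[C@H]1CCC2C(=O)OC(C)(C)C | intermediate
18 | 1,2,4-trioxolane (ozonide) of the vinyl group of 17 | COC(=O)[C@]1(C)[C@H](C3OCOO3)C[C@]2(C(C)=O)[C@H]1CCC2C(=O)OC(C)(C)C | intermediate (not isolated)
19 | 5-formyl analogue of 17 (keto aldehyde) | COC(=O)[C@]1(C)[C@H](C=O)C[C@]2(C(C)=O)[C@H]1CCC2C(=O)OC(C)(C)C | intermediate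
20 | aldol adduct, 2-tert-butyl 6-methyl 8-hydroxy-6-methyl-10-oxotricyclo[5.3.1.0(1,5)]undecane-2,6-dicarboxylate | COC(=O)[C@]1(C)[C@@H]2C(O)CC(=O)[C@@]3(C2)[C@H]1CCC3C(=O)OC(C)(C)C | intermediate (not isolated)
21 | 2-tert-butyl 6-methyl 6-methyl-10-oxotricyclo[5.3.1.0(1,5)]undec-8-ene-2,6-dicarboxylate (6-CO2Me endo, syn to the C8=C9 bridge; 6-CH3 exo, syn to C11; H5 endo) | COC(=O)[C@]1(C)[C@@H]2C=CC(=O)[C@@]3(C2)[C@H]1CCC3C(=O)OC(C)(C)C | intermediate
22 | 10-(methoxymethylidene) analogue of 21 (E/Z) | COC(=O)[C@]1(C)[C@@H]2C=CC(=COC)[C@@]3(C2)[C@H]1CCC3C(=O)OC(C)(C)C | intermediate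
23 | 10-formyl-6-(methoxycarbonyl)-6-methyltricyclo[5.3.1.0(1,5)]undec-8-ene-2-carboxylic acid | COC(=O)[C@]1(C)[C@@H]2C=CC(C=O)[C@@]3(C2)[C@H]1CCC3C(=O)O | intermediate (not isolated)
24 | dienol lactone: target skeleton with C13 as lactone carbonyl (cis-fused at C1–C2) | COC(=O)[C@]1(C)[C@@H]2C=CC3=COC(=O)[C@@H]4CC[C@@H]1[C@]34C2 | intermediate
25 | lactol: target skeleton with OH on C13 (anomers) | COC(=O)[C@]1(C)[C@@H]2C=CC3=COC(O)[C@@H]4CC[C@@H]1[C@]34C2 | intermediate
26 | CNP0315847.1, the 13-O-(3-methylbutanoyl) lactol methyl ester | COC(=O)[C@]1(C)[C@@H]2C=CC3=CO[C@@H](OC(=O)CC(C)C)[C@@H]4CC[C@@H]1[C@]34C2 | target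

**Step count and risks**

Total step count: 17. Longest linear sequence: 17 steps (1 to 26).

Steps most likely to fail:

Step 9. Rhodium may insert into the C6–C7 bond, or the σ-alkyl rhodium may fail to add to the alkene carbon that is flanked by the quaternary ketal carbon, so that β-hydride elimination to open-chain dienes or alkene migration into conjugation with the ester takes over. The fallback sets out from 12 and comes back at 16; it changes the ene partner from a ketal-flanked to a carbinol-flanked alkene before the cycloaddition. The ketal of 12 would be hydrolysed (pyridinium 4-toluenesulfonate, wet acetone) to the α-methylidene ketone F1. Luche reduction (NaBH4, CeCl3·7H2O, MeOH, −40 °C) would give the allylic alcohol F2, and silylation (Et3SiCl, imidazole) the triethylsilyl ether F3, whose alkene bears a secondary instead of a quaternary carbon. The same type of cycloaddition ([Rh(CO)2Cl]2, toluene, 110 °C) would then give the cycloadduct F4. CrO3/H2SO4 in acetone would remove both silyl groups and oxidise the carbinol to the methyl ketone and CH2OH to the acid, which is 16.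

Step 14. 1,2-Addition of the ylide to the hindered enone carbonyl next to quaternary C1 may be too slow, leaving ylide decomposition as the main event. The fallback sets out from 21 and comes back at 24. Corey–Chaykovsky epoxidation (Me3SI, KN(SiMe3)2, THF, 0 °C; the small sulfonium methylide adds 1,2) would give the spiro vinyl epoxide F5. Meinwald rearrangement (BF3·OEt2, CH2Cl2, −78 °C; allylic cation, hydride shift) would give the β,γ-unsaturated aldehyde tert-butyl ester F6. F6 would then be taken through the acidolysis and enol lactonisation of step 15 to 24.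

Step 15. The sensitive β,γ-unsaturated aldehyde may be acetylated at the dienol oxygen instead of lactonising, and the two C2 epimers may not converge. The fallback sets out from 22 and comes back at 25; it closes the oxygen ring at the aldehyde oxidation level. Acidolysis as in step 15 would give acid 23, which is isolated. Thioesterification (EtSH, EDC·HCl, DMAP, CH2Cl2) would give the S-ethyl thioester F7. Fukuyama reduction (Et3SiH, Pd on carbon, zerovalent palladium, acetone, rt) would give the dialdehyde F8. With Et3N, C2 of F8 (now α to an aldehyde) would epimerise, and the cis isomer would close to lactol 25.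

Further compounds
F1 | step 9 | tert-butyl 2-{2-[(1R,2S,3R)-2-{[(tert-butyldimethylsilyl)oxy]methyl}-3-ethenyl-2-methylcyclopropyl]ethyl}-3-methylidene-4-oxopentanoate | CC(C)(C)[Si](C)(C)OC[C@@]1(C)[C@H](CCC(C(=O)OC(C)(C)C)C(=C)C(C)=O)[C@H]1C=C
F2 | step 9 | 4-hydroxy analogue of F1 (allylic alcohol) | CC(C)(C)[Si](C)(C)OC[C@@]1(C)[C@H](CCC(C(=O)OC(C)(C)C)C(=C)C(C)O)[C@H]1C=C
F3 | step 9 | triethylsilyl ether of F2 | CC(C)(C)[Si](C)(C)OC[C@@]1(C)[C@H](CCC(C(=O)OC(C)(C)C)C(=C)C(C)O[Si](CC)(CC)CC)[C@H]1C=C
F4 | step 9 | cycloadduct of F3, analogue of 13 with a 1-[(triethylsilyl)oxy]ethyl group on C1 | CC(C)(C)[Si](C)(C)OC[C@]1(C)[C@H](C=C)C[C@]2(C(C)O[Si](CC)(CC)CC)[C@H]1CCC2C(=O)OC(C)(C)C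
F5 | step 14 | spiro epoxide at C10 of enone 21 | COC(=O)[C@]1(C)[C@@H]2C=CC4(CO4)[C@@]3(C2)[C@H]1CCC3C(=O)OC(C)(C)C
F6 | step 14 | 2-tert-butyl 6-methyl 10-formyl-6-methyltricyclo[5.3.1.0(1,5)]undec-8-ene-2,6-dicarboxylate | COC(=O)[C@]1(C)[C@@H]2C=CC(C=O)[C@@]3(C2)[C@H]1CCC3C(=O)OC(C)(C)C
F7 | step 15 | S-ethyl thioester of acid 23 | COC(=O)[C@]1(C)[C@@H]2C=CC(C=O)[C@@]3(C2)[C@H]1CCC3C(=O)SCC
F8 | step 15 | methyl 2,10-diformyl-6-methyltricyclo[5.3.1.0(1,5)]undec-8-ene-6-carboxylate | COC(=O)[C@]1(C)[C@@H]2C=CC(C=O)[C@@]3(C2)[C@H]1CCC3C=O
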